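**Plan**

1. Retrosynthesis (germacrane numbering: C1 ketone, C2=C3 furanone alkene, C4 methyl-bearing CH, C5 carbinol, C6 ester carbon, C7/C8 lactone fusion, C10 quaternary ether carbon, C11–C13 acrylate unit). The C6 methacrylate and the lactone bond C8–O–C12 are cut last, the C5/C6 diol is traced to an E C5=C6 alkene, and the furanone O–C3 bond to a C10 hydroxyl plus a 3-ethoxy enone.
2. Enabling feature: the ten-membered carbocycle C1–C10 then holds the oxy-Cope retron C1(=O)–C2=C3(O)–C4–C5=C6. Cutting C3–C4 and joining C1–C6 folds it into the cyclohexane C1/C10/C9/C8/C7/C6 with an ethoxyethynyl carbinol at C1 and an (E)-propenyl group at C6, which is an oxygenated carvone.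
3. Forward: (S)-carvone is oxygenated at C12 and C8, its carbonyl is transposed to C1, and the ring is epoxidised, propenylated at C6 and alkynylated at C1. The six-membered ring is then expanded to the ten-membered ring (step 12), the furanone is closed (step 13) and the lactone last (step 18).
4. Stereochemistry: C7 comes from carvone, C8 from enolate hydroxylation anti to C7, and C10 from hydroxyl-directed epoxidation. The C1 carbinol (anti to the epoxide) and C6 (anti to C7) only steer the chair transition state that sets C4 and the E alkene. C5 and C6 come from syn-osmylation of the exposed alkene face.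

Key step: step 12

Convention: germacrane numbering is used for every intermediate; in the six-membered ring β is the face of the C7 side chain and α the opposite face.
Remark: (S)-carvone is required because the carbonyl is moved from C9 to C1 on the way, which turns the easily made α′ oxygen (C8) into the γ oxygen the plan needs.
Assumption: the ring-expanded enol ether is drawn with the ethoxy group trans to C1 across C2=C3; either geometry passes through the same tetrahedral C3 intermediate when the furanone closes.

**Step 1**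
Reactants: 1 (S)-carvone (C9 ketone, C10(CH3)=C1 alkene, C6 and C8 methylenes, C7 bearing the β isopropenyl group C11–C13)
Product: 2 12-chloro-(S)-carvone (side chain now CH2=C(CH2Cl)–)
Conditions: Ca(OCl)2, CO2 (dry ice), CH2Cl2/H2O, 0 °C
Reagents that add atoms: calcium hypochlorite Ca(OCl)2, [Ca+2].[O-]Cl.[O-]Cl
Why: Ene-type allylic chlorination by HOCl formed in the flask should attack only the electron-rich 1,1-disubstituted alkene, the enone alkene being too electron-poor, and it leaves the C7 stereocentre untouched.

**Step 2**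
Reactants: 2 12-chloro-(S)-carvone
Product: 4 12-hydroxy-(S)-carvone, via 12-acetoxy-(S)-carvone 3 (not isolated)
Conditions: KOAc, n-Bu4NI (cat.), DMF, rt; then K2CO3 (cat.), MeOH, 0 °C
Reagents that add atoms: potassium acetate, CC(=O)[O-].[K+]
Why: SN2 displacement of the primary allylic chloride by acetate followed by carbonate-catalysed methanolysis (transesterification) should give the allylic alcohol without a base strong enough to form the enolate that would alkylate itself.

**Step 3**
Reactants: 4 12-hydroxy-(S)-carvone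
Product: 6 8α,12-dihydroxy-(S)-carvone (8-OH trans to the C7 side chain), via dipotassium dienolate alkoxide 5 (not isolated)
Conditions: KN(SiMe3)2 (2.2 equiv), THF, −78 °C; then 2-(phenylsulfonyl)-3-phenyloxaziridine, −78 °C; aq NH4Cl
Reagents that add atoms: 2-(phenylsulfonyl)-3-phenyloxaziridine, O=S(=O)(c1ccccc1)N1OC1c1ccccc1
Why: Enolate hydroxylation with an N-sulfonyloxaziridine: the kinetic cross-conjugated potassium dienolate (the C12 alkoxide is a spectator) should be oxidised at C8 on the face away from the adjacent C7 side chain, which sets the 8α hydroxyl trans to it.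

**Step 4**
Reactants: 6 8α,12-dihydroxy-(S)-carvone
Product: 7 8α,12-bis(tert-butyldimethylsilyloxy)-(S)-carvone
Conditions: TBSCl (2.5 equiv), imidazole, DMF, rt
Reagents that add atoms: tert-butyldimethylsilyl chloride, CC(C)(C)[Si](C)(C)Cl
Why: Imidazole-promoted silylation should cap the primary allylic and the secondary α-keto hydroxyl alike and so protect both future lactone oxygens through the basic, hydridic and oxidative steps that follow.

**Step 5**
Reactants: 7 bis-silyl ether
Product: 8 1α,10α-epoxy-8α,12-bis(TBSO)-9-ketone (epoxide trans to the C7 side chain)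
Conditions: 30% H2O2, NaOH (cat.), MeOH, 0 °C
Reagents that add atoms: hydrogen peroxide, OO
Why: Weitz–Scheffer nucleophilic epoxidation should proceed, as with carvone itself, by axial conjugate addition of hydroperoxide at C1 anti to the equatorial C7 side chain, giving the α epoxide.

**Step 6**
Reactants: 8 epoxy ketone
Product: 10 allylic alcohol (C1 α-OH, C9=C10 alkene with C10 methyl, C8 α-OTBS, C7 β-side chain CH2=C(CH2OTBS)–, C6 methylene), via epoxy ketone hydrazone 9 (not isolated)
Conditions: N2H4·H2O, AcOH (cat.), MeOH, 0 °C to rt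
Reagents that add atoms: none
Why: Wharton rearrangement: the epoxy hydrazone should fragment with loss of N2 so that the oxygen moves from C9 to C1 with retention at C1 and the alkene appears at C9=C10, which turns the α′ oxygen at C8 into the γ oxygen of a carveol.

**Step 7**
Reactants: 10 allylic alcohol
Product: 11 9α,10α-epoxy-1α-ol (epoxide cis to the C1 hydroxyl)
Conditions: VO(acac)2 (cat.), t-BuOOH, CH2Cl2, 0 °C to rt
Reagents that add atoms: tert-butyl hydroperoxide, CC(C)(C)OO
Why: Vanadium-catalysed hydroxyl-directed epoxidation should deliver oxygen to C9=C10 on the face of the pseudo-axial C1 hydroxyl (α) and leave the undirected side-chain alkene alone, which fixes the configuration of the future C10 carbinol.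

**Step 8**
Reactants: 11 epoxy alcohol
Product: 12 9α,10α-epoxy-1-ketone (C10 β-methyl, C8 α-OTBS, C7 β-side chain)
Conditions: Dess–Martin periodinane, pyridine, CH2Cl2, rt
Reagents that add atoms: none
Why: Dess–Martin oxidation of the secondary alcohol under pyridine buffering should give the α,β-epoxy ketone without opening the epoxide or touching the silyl ethers.

**Step 9**
Reactants: 12 epoxy ketone; 13 (E)-1-bromoprop-1-ene
Product: 14 6α-[(E)-prop-1-enyl]-9α,10α-epoxy-1-ketone (propenyl trans to the C7 side chain)
Conditions: Pd2(dba)3 (cat.), P(t-Bu)3 (cat.), LiN(SiMe3)2 (2.2 equiv), THF, 0 °C to rt; AcOH quench at −78 °C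
Reagents that add atoms: none
Why: Palladium-catalysed α-alkenylation of a ketone enolate: C6 is the only enolisable position, oxidative addition and reductive elimination should keep the E geometry of 13, and the propenyl group should enter anti to the C7 side chain, which is also the thermodynamically preferred trans-diequatorial arrangement.

**Step 10**
Reactants: 14 propenyl epoxy ketone; 15 ethoxyacetylene
Product: 16 1β-(ethoxyethynyl)-1α-hydroxy-9α,10α-epoxide (alkynyl trans to the C6 propenyl group, hydroxyl cis to the epoxide)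
Conditions: 15, n-BuLi, THF, −78 °C; CeCl3; then 14, −78 °C; aq NaHCO3
Reagents that add atoms: none
Why: 1,2-Addition of the weakly basic cerium acetylide should spare the acidic allylic C6 proton and attack the carbonyl anti to the epoxide oxygen (polar Felkin–Anh control), which places the ethoxyethynyl group β, trans to the C6 propenyl group, and the hydroxyl cis to the epoxide.

**Step 11**
Reactants: 16 epoxy carbinol
Product: 17 1β-(ethoxyethynyl)-1α,10α-dihydroxy cyclohexane (10β-methyl, C9 methylene, 8α-OTBS, 7β-side chain, 6α-(E)-propenyl)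
Conditions: LiBHEt3, THF, 0 °C to rt; aq NaHCO3 (non-oxidative work-up)
Reagents that add atoms: none
Why: SN2 hydride opening of the trisubstituted epoxide at its less substituted carbon C9 should give the tertiary C10 alcohol with the C10–O bond and thus the 10α configuration untouched, the cis epoxy alkoxide being unable to undergo Payne migration and the borohydride leaving the alkyne alone.

**Step 12**
Reactants: 17 ethoxyethynyl propenyl cyclohexanediol
Product: 19 ten-membered (5E)-3-ethoxy-10-hydroxy-2,5-dien-1-one (C4, C7, C8, C10 as in the target; 8-OTBS, 12-OTBS), via dipotassium allenolate 18 (not isolated)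
Conditions: KH (3 equiv), 18-crown-6 (3 equiv), THF, 0 °C to rt; then pH 7 phosphate buffer, −78 °C
Reagents that add atoms: none
Why: Proposed new method: the crown-ether-separated C1 potassium alkoxide weakens the C1–C6 bond and triggers a [3,3] shift in which the ynol-ether carbon C3 bonds to C4 while C1–C6 breaks, giving a ten-membered 3-ethoxy allenolate that is C-protonated on quench to the β-ethoxy enone; the closest known reaction is the anionic oxy-Cope ring expansion of 1-alkynyl-2-alkenylcyclohexanols to cyclodeca-2,5-dienones, the alkoxy substituent on the alkyne being the untested element. The ten-membered carbocycle is not closed end to end: it appears by cleavage of the bond that the cyclohexane shares with the six-centre chair-like transition state, a four-atom ring expansion. The new stereocentre C4 is set by that transition state: with the ethoxyethynyl and propenyl groups trans-diequatorial and H6 eclipsing the propenyl π-bond (least A1,3 strain), C3 can reach only the alkene face syn to C1, which gives 4S from the E-propenyl group and at the same time the E C5=C6 alkene. The step needs the sigmatropic path to outrun loss of ethoxyacetylide from the alkoxide and attack of the C10 alkoxide on the ynol ether; the low temperature allowed by the dissociated alkoxide and the gauche, pre-organised enyne should secure this. Any material that loses ethoxide and closes to the furanone in the flask converges with step 13.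

**Step 13**
Reactants: 19 3-ethoxy dienone
Product: 20 furanone (O bridging C3 and C10, C1 ketone, C2=C3; E C5=C6; 8-OTBS, 12-OTBS)
Conditions: PPTS (cat.), CH2Cl2, rt
Reagents that add atoms: none
Why: Acid-catalysed addition–elimination (vinylogous transesterification): the C10 hydroxyl should add to C3 of the protonated β-ethoxy enone and ethanol should leave, the standard cyclodehydration route to 3(2H)-furanones, so that either enol ether geometry converges and no stereocentre is affected.

**Step 14**
Reactants: 20 furanone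
Product: 21 (5S,6S)-5,6-diol (8-OTBS, 12-OTBS)
Conditions: OsO4 (cat.), NMO, acetone/H2O, 0 °C
Reagents that add atoms: osmium tetroxide, O=[Os](=O)(=O)=O; N-methylmorpholine N-oxide, C[N+]1([O-])CCOCC1; water, O
Why: Upjohn dihydroxylation should pick the strained E C5=C6 alkene of the nine-membered oxa-bridged ring over the hindered, inductively deactivated 2-(silyloxymethyl)allyl alkene and the push–pull furanone alkene, and syn addition on the only exposed face, the one turned away from the furanone, should give the 5S,6S diol.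

**Step 15**
Reactants: 21 diol
Product: 22 5-O-triethylsilyl ether (6-OH free)
Conditions: Et3SiCl (1.1 equiv), imidazole, CH2Cl2, −20 °C
Reagents that add atoms: triethylsilyl chloride, CC[Si](Cl)(CC)CC
Why: Silylation under mild imidazole conditions should select the less hindered C5 hydroxyl, since the C6 hydroxyl is wedged between the branched C7 side chain and the C8 silyl ether.

**Step 16**
Reactants: 22 C5 silyl ether; 23 methacrylic anhydride
Product: 24 6-O-methacrylate (5-OTES, 8-OTBS, 12-OTBS)
Conditions: 23, DMAP, Et3N, CH2Cl2, rt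
Reagents that add atoms: none
Why: DMAP-catalysed acyl transfer (Steglich-type acylation) should esterify the one remaining, hindered secondary hydroxyl at C6.

**Step 17**
Reactants: 24 methacrylate
Product: 25 5,8,12-triol 6-methacrylate
Conditions: HF·pyridine, pyridine, THF, 0 °C to rt
Reagents that add atoms: none
Why: Fluoride-induced cleavage of the triethylsilyl and both tert-butyldimethylsilyl ethers under buffered acidic conditions should free the C5, C8 and C12 hydroxyls without the acyl migration that basic fluoride could cause.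

**Step 18**
Reactants: 25 triol
Product: 28 CNP0195404.1, via hydroxy enal 26 (not isolated), via lactol 27 (not isolated)
Conditions: MnO2 (excess), CH2Cl2, rt
Reagents that add atoms: none
Why: MnO2 oxidative lactonisation: the primary allylic alcohol should be oxidised to the enal, which should close to the five-membered lactol with the C8 hydroxyl (favoured over the bridged six-membered lactol with the C5 hydroxyl) and be oxidised on to the trans-fused α-methylene lactone, the saturated C5 hydroxyl being inert to MnO2.

**Compound list**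

1 | (S)-carvone | CC1=CC[C@H](C(C)=C)CC1=O | starting material
2 | 12-chloro-(S)-carvone | CC1=CC[C@H](C(=C)CCl)CC1=O | intermediate
3 | 12-acetoxy-(S)-carvone | CC1=CC[C@H](C(=C)COC(C)=O)CC1=O | intermediate
4 | 12-hydroxy-(S)-carvone | CC1=CC[C@H](C(=C)CO)CC1=O | intermediate
5 | dipotassium dienolate alkoxide of 4 | [K+].[K+].CC1=CC[C@H](C(=C)C[O-])C=C1[O-] | intermediate
6 | 8α,12-dihydroxy-(S)-carvone | CC1=CC[C@H](C(=C)CO)[C@@H](O)C1=O | intermediate
7 | 8α,12-bis(TBSO)-(S)-carvone | CC1=CC[C@H](C(=C)CO[Si](C)(C)C(C)(C)C)[C@@H](O[Si](C)(C)C(C)(C)C)C1=O | intermediate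
8 | 1α,10α-epoxy-9-ketone | C[C@]12O[C@H]1C[C@H](C(=C)CO[Si](C)(C)C(C)(C)C)[C@@H](O[Si](C)(C)C(C)(C)C)C2=O | intermediate
9 | epoxy ketone hydrazone | C[C@]12O[C@H]1C[C@H](C(=C)CO[Si](C)(C)C(C)(C)C)[C@@H](O[Si](C)(C)C(C)(C)C)C2=NN | intermediate
10 | 1α-hydroxy-9-ene (transposed allylic alcohol) | O[C@@H]1C(C)=C[C@H](O[Si](C)(C)C(C)(C)C)[C@@H](C(=C)CO[Si](C)(C)C(C)(C)C)C1 | intermediate
11 | 9α,10α-epoxy-1α-ol | O[C@@H]1[C@]2(C)O[C@@H]2[C@H](O[Si](C)(C)C(C)(C)C)[C@@H](C(=C)CO[Si](C)(C)C(C)(C)C)C1 | intermediate
12 | 9α,10α-epoxy-1-ketone | O=C1[C@]2(C)O[C@@H]2[C@H](O[Si](C)(C)C(C)(C)C)[C@@H](C(=C)CO[Si](C)(C)C(C)(C)C)C1 | intermediate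
13 | (E)-1-bromoprop-1-ene | C/C=C/Br | starting material
14 | 6α-(E)-propenyl epoxy ketone | O=C1[C@]2(C)O[C@@H]2[C@H](O[Si](C)(C)C(C)(C)C)[C@@H](C(=C)CO[Si](C)(C)C(C)(C)C)[C@@H]1/C=C/C | intermediate
15 | ethoxyacetylene | CCOC#C | starting material
16 | 1β-(ethoxyethynyl)-1α-hydroxy epoxide | CCOC#C[C@@]1(O)[C@]2(C)O[C@@H]2[C@H](O[Si](C)(C)C(C)(C)C)[C@@H](C(=C)CO[Si](C)(C)C(C)(C)C)[C@@H]1/C=C/C | intermediate
17 | ethoxyethynyl propenyl cyclohexane-1α,10α-diol | CCOC#C[C@@]1(O)[C@](C)(O)C[C@H](O[Si](C)(C)C(C)(C)C)[C@@H](C(=C)CO[Si](C)(C)C(C)(C)C)[C@@H]1/C=C/C | intermediate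
18 | dipotassium allenolate of the ring-expanded product | [K+].[K+].CCOC1=C=C([O-])[C@](C)([O-])C[C@H](O[Si](C)(C)C(C)(C)C)[C@@H](C(=C)CO[Si](C)(C)C(C)(C)C)/C=C/[C@@H]1C | intermediate
19 | ten-membered 3-ethoxy dienone | CCO/C1=C/C(=O)[C@](C)(O)C[C@H](O[Si](C)(C)C(C)(C)C)[C@@H](C(=C)CO[Si](C)(C)C(C)(C)C)/C=C/[C@@H]1C | intermediate
20 | furanone with E C5=C6 alkene | C[C@H]1/C=C/[C@H](C(=C)CO[Si](C)(C)C(C)(C)C)[C@@H](O[Si](C)(C)C(C)(C)C)C[C@@]2(C)OC1=CC2=O | intermediate
21 | (5S,6S)-diol | O[C@@H]1[C@@H](O)[C@H](C)C2=CC(=O)[C@@](C)(C[C@H](O[Si](C)(C)C(C)(C)C)[C@H]1C(=C)CO[Si](C)(C)C(C)(C)C)O2 | intermediate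
22 | 5-O-triethylsilyl ether | O[C@@H]1[C@@H](O[Si](CC)(CC)CC)[C@H](C)C2=CC(=O)[C@@](C)(C[C@H](O[Si](C)(C)C(C)(C)C)[C@H]1C(=C)CO[Si](C)(C)C(C)(C)C)O2 | intermediate
23 | methacrylic anhydride | C=C(C)C(=O)OC(=O)C(C)=C | starting material
24 | 6-O-methacrylate, fully silylated | C=C(C)C(=O)O[C@@H]1[C@@H](O[Si](CC)(CC)CC)[C@H](C)C2=CC(=O)[C@@](C)(C[C@H](O[Si](C)(C)C(C)(C)C)[C@H]1C(=C)CO[Si](C)(C)C(C)(C)C)O2 | intermediate
25 | 5,8,12-triol 6-methacrylate | C=C(C)C(=O)O[C@@H]1[C@@H](O)[C@H](C)C2=CC(=O)[C@@](C)(C[C@H](O)[C@H]1C(=C)CO)O2 | intermediate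
26 | hydroxy enal | C=C(C)C(=O)O[C@@H]1[C@@H](O)[C@H](C)C2=CC(=O)[C@@](C)(C[C@H](O)[C@H]1C(=C)C=O)O2 | intermediate
27 | lactol | C=C(C)C(=O)O[C@@H]1[C@@H](O)[C@H](C)C2=CC(=O)[C@@](C)(C[C@@H]3OC(O)C(=C)[C@@H]13)O2 | intermediate
28 | CNP0195404.1 | C=C(C)C(=O)O[C@@H]1[C@@H](O)[C@H](C)C2=CC(=O)[C@@](C)(C[C@@H]3OC(=O)C(=C)[C@@H]13)O2 | target

**Totals**

Total step count: 18. Longest linear sequence: 18 steps from (S)-carvone.

**Steps most likely to fail**

Step 12 (proposed new method). What may go wrong: the tertiary propargylic alkoxide may fragment back to the ketone and ethoxyacetylide, or the C10 alkoxide may cyclise onto the ynol ether, before the sigmatropic shift takes place. The fallback sets out from 14 and returns at 20, using only known chemistry. HC≡CMgBr with CeCl3 (THF, −78 °C) should add anti to the epoxide to give the ethynyl epoxy carbinol F1. LiBHEt3 opens the epoxide to the ethynyl diol F2. KN(SiMe3)2 (2 equiv) and 18-crown-6 then bring about the known anionic oxy-Cope ring expansion of a 1-ethynyl-2-alkenylcyclohexanol to the cyclodeca-2,5-dienone F3, through the same chair and so with the same C4 configuration and E alkene. Conjugate addition of the C10 hydroxyl to C3 (DBU, CH2Cl2) closes the tetrahydrofuran-3-one F4. Saegusa–Ito dehydrogenation by way of the trimethylsilyl enol ether F5 (Me3SiOTf, Et3N; then Pd(OAc)2, MeCN) installs the C2=C3 bond of 20.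

Step 9. What may go wrong: once the more acidic product is deprotonated, the propenyl double bond may migrate into conjugation with the ketone or C6 may epimerise, and coupling of the hindered enolate may be slow. The fallback sets out from 12 and returns at 14. LiN(i-Pr)2 then allyl bromide (THF, −78 °C) alkylates C6 anti to the C7 side chain to give the 6α-allyl epoxy ketone F6. One-position alkene migration with RuHCl(CO)(PPh3)3 (toluene, 80 °C) then gives the (E)-propenyl ketone 14 under neutral conditions.

Step 14. What may go wrong: osmylation of the 1,1-disubstituted side-chain alkene may compete with that of C5=C6. The fallback sets out from 20 and returns at 28. It closes the lactone before the alkene is oxidised, so that the side-chain alkene is an electron-poor acrylate when OsO4 is used. HF·pyridine gives the furanone diol F7. MnO2 gives the α-methylene lactone F10 by way of the hydroxy enal F8 and the lactol F9. OsO4/NMO then gives the lactone diol F11, Et3SiCl/imidazole the C5 silyl ether F12, methacrylic anhydride/DMAP the C6 methacrylate F13, and HF·pyridine the target 28.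

**Further compounds**

F1 | step 12 | 1β-ethynyl-1α-hydroxy-9α,10α-epoxide | C#C[C@@]1(O)[C@]2(C)O[C@@H]2[C@H](O[Si](C)(C)C(C)(C)C)[C@@H](C(=C)CO[Si](C)(C)C(C)(C)C)[C@@H]1/C=C/C
F2 | step 12 | 1β-ethynyl-1α,10α-diol | C#C[C@@]1(O)[C@](C)(O)C[C@H](O[Si](C)(C)C(C)(C)C)[C@@H](C(=C)CO[Si](C)(C)C(C)(C)C)[C@@H]1/C=C/C
F3 | step 12 | ten-membered (2Z,5E)-10-hydroxy-2,5-dien-1-one | C[C@H]1/C=C/[C@H](C(=C)CO[Si](C)(C)C(C)(C)C)[C@@H](O[Si](C)(C)C(C)(C)C)C[C@@](C)(O)C(=O)/C=C\1
F4 | step 12 | 3,10-epoxy-1-ketone (tetrahydrofuran-3-one, C3 configuration not fixed) | C[C@H]1/C=C/[C@H](C(=C)CO[Si](C)(C)C(C)(C)C)[C@@H](O[Si](C)(C)C(C)(C)C)C[C@@]2(C)OC1CC2=O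
F5 | step 12 | trimethylsilyl enol ether of F4 | C[C@H]1/C=C/[C@H](C(=C)CO[Si](C)(C)C(C)(C)C)[C@@H](O[Si](C)(C)C(C)(C)C)C[C@@]2(C)OC1C=C2O[Si](C)(C)C
F6 | step 9 | 6α-allyl-9α,10α-epoxy-1-ketone | O=C1[C@]2(C)O[C@@H]2[C@H](O[Si](C)(C)C(C)(C)C)[C@@H](C(=C)CO[Si](C)(C)C(C)(C)C)[C@@H]1CC=C
F7 | step 14 | furanone 8,12-diol | C[C@H]1/C=C/[C@H](C(=C)CO)[C@@H](O)C[C@@]2(C)OC1=CC2=O
F8 | step 14 | furanone hydroxy enal | C[C@H]1/C=C/[C@H](C(=C)C=O)[C@@H](O)C[C@@]2(C)OC1=CC2=O
F9 | step 14 | furanone lactol | C[C@H]1/C=C/[C@@H]2C(=C)C(O)O[C@H]2C[C@@]3(C)OC1=CC3=O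
F10 | step 14 | furanone α-methylene lactone with E C5=C6 alkene | C[C@H]1/C=C/[C@@H]2C(=C)C(=O)O[C@H]2C[C@@]3(C)OC1=CC3=O
F11 | step 14 | lactone (5S,6S)-diol | O[C@@H]1[C@@H](O)[C@H](C)C2=CC(=O)[C@@](C)(C[C@@H]3OC(=O)C(=C)[C@@H]13)O2
F12 | step 14 | lactone diol 5-O-triethylsilyl ether | O[C@@H]1[C@@H](O[Si](CC)(CC)CC)[C@H](C)C2=CC(=O)[C@@](C)(C[C@@H]3OC(=O)C(=C)[C@@H]13)O2
F13 | step 14 | 5-O-triethylsilyl ether of the target | C=C(C)C(=O)O[C@@H]1[C@@H](O[Si](CC)(CC)CC)[C@H](C)C2=CC(=O)[C@@](C)(C[C@@H]3OC(=O)C(=C)[C@@H]13)O2
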